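Two questions stand on this flask, both about the excess of right-handed over left-handed substrate among what is left: does it reach the level asked, and how high does it climb?

* whether the excess of right-handed substrate over left-handed substrate among what is left of the two reaches 95% by 1.0 h (yes / no)
* the highest excess of right-handed substrate over left-handed substrate among what is left of the two up to 1.0 h

- Thursday's: left-handed substrate 0.75 M; right-handed substrate 0.75 M; reagent 1.2 M; free catalyst 210 mM; run made earlier
- flask: left-handed substrate 1.5 M; reagent 1.20 M; free catalyst 210 mM; right-handed substrate 1.5 M; time 1.0 h

Thursday's run (percent of the left-handed substrate and right-handed substrate together charged)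

| time / min | right-handed substrate / % | left-handed substrate / % |
|---|---|---|
| 4.00 | 47.5 | 29.5 |
| 8.00 | 47.8 | 27.2 |
| 15.0 | 47.9 | 25.6 |
| 25.0 | 47.0 | 23.9 |
| 50.0 | 47.1 | 23.0 |

(standard deviation of a reading: 0.5 percentage points)

- free catalyst is single-handed; left-handed substrate and right-handed substrate are mirror images of each other, charged as a racemate, each of them at the stated concentration

1. In Thursday's run the left-handed substrate flattens near 23.0% at 50.0 min, with about 0.795 M of reagent remaining by balance, so the catalyst looks like what fails.

2. This reckoning assumes that left-handed substrate goes at a rate proportional to itself, reagent and working catalyst, and that the catalyst dies by the clock, whatever it turns over. Thursday's last reading then gives 0.811 /M. This is the catalyst dose: the rate constant times working catalyst summed over time, which serves as the clock of a second-order law between left-handed substrate and reagent. It equals the logarithm of how far the reagent-to-substrate ratio has moved, divided by the difference of the two charges, with right-handed use neglected.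

3. The first way copies Thursday's fraction, keeping 46.0% of the left-handed charge and Thursday's read excess of 34.4%. But that leaves this flask 0.390 M of reagent, less than Thursday's 0.795 M. This way cheats by treating the reagent level as unchanged.

4. The second way spends the same dose on this flask's charges and leaves 0.805 M of left-handed substrate. The read selectivity factor of about 13.0 leaves 1.43 M of right-handed substrate. The excess is then 28.0%, lower than the first way and below 95%. This is the number to commit to.

5. The forecast says no, with a top of 18% (range 12% to 36%): “I lean towards turnover”. Its top is lower than this reckoning.

6. The flask gives no and a top of 27.6%, keeping 54% of its left-handed charge against 53.7% reckoned.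

    reagent + free catalyst + left-handed substrate → free catalyst + left-handed product (k = 0.0863 /M²/s)
    reagent + free catalyst + right-handed substrate → free catalyst + right-handed product (k = 0.00734 /M²/s)
    2 free catalyst → spent catalyst A (k = 0.260 /M/s)
    reagent → decomposition product (k = 9.47 × 10⁻⁶ /s)
    reagent + free catalyst → spent catalyst B (k = 8.74 × 10⁻⁴ /M/s)

In this flask, the largest single effect on the excess comes from the path from 2 free catalyst to spent catalyst A: in the simulated run without that path, the excess at 1.00 h is 49.6% rather than 27.6%, and the part of both substrates reacted is 39.6% rather than 25.6%. With 2.0 M of reagent, the same dose leaves 0.500 M, or 33.3% of the left-handed charge, and an excess of 46.8%. That neighbour flask keeps 36% of its left-handed charge and tops out at 43.7%.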